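**Retrosynthetic overview**
- The route rests on reading ring A (C1 side chain, C2 OMe, C3 OMe, C4 phenethyl, C5 H, C6 OMe) as the dehydrogenated, O-methylated form of 4-methoxy-5-(2-phenylethyl)cyclohexane-1,3-dione, with carbonyls at C2 and C6 and C1 the only carbon flanked by both.
- The tertiary alcohol comes from Markovnikov hydration of a C1 prenyl group, which is introduced by C-alkylation of the dione at C1 before ring A is aromatized.
- Aromatization is done late on the bis-silyl dienol ether, so the ortho-prenyl resorcinol is never exposed to the oxidant; the silyl groups are then exchanged for methyl.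
- The dione comes from one annulation: conjugate addition of dimethyl methoxymalonate to (E)-6-phenylhex-3-en-2-one (C3–C4 bond), then Claisen closure of the methyl ketone onto an ester (C1–C2 bond), then ester hydrolysis and decarboxylation.
- Ring A is the only ring formed (step 2); the phenyl ring is bought in with 3-phenylpropanal.

Key step: step 2

Assumption: the target has no stereocentre; intermediates 5 to 11 carry transient stereocentres, are handled as racemic diastereomer mixtures and are drawn without stereodescriptors, and the 1,3-diones are written as diketo tautomers.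

**Step 1**
Reactants: 1 3-phenylpropanal; 2 1-(triphenylphosphoranylidene)propan-2-one
Product: 3 (E)-6-phenylhex-3-en-2-one
Conditions: CH2Cl2, rt to reflux
Reagents that add atoms: none
Why: Wittig olefination with a ketone-stabilized ylide should give the conjugated enone with the usual E selectivity of stabilized ylides.

**Step 2**
Reactants: 3 (E)-6-phenylhex-3-en-2-one; 4 dimethyl 2-methoxymalonate
Product: 6 methyl 1-methoxy-2,4-dioxo-6-(2-phenylethyl)cyclohexane-1-carboxylate (racemic diastereomer mixture), via Michael adduct 5 (not isolated)
Conditions: NaOMe (1.1 equiv), MeOH, 0 °C to reflux; then aq. HCl to pH 2, 0 °C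
Reagents that add atoms: none
Why: Methoxide generates the tertiary anion of 4, which adds reversibly in the 1,4 sense to enone 3 and forms the C3–C4 bond of adduct 5. Methoxide then equilibrates the ketone enolates of 5, and the methyl enolate attacks one of the two ester carbonyls in a 6-exo-trig Claisen (Dieckmann-type) closure that forms C1–C2 and expels methoxide. Deprotonation of the new 1,3-dione at C1 gives a stabilized enolate, which drains both equilibria toward ring A and shields the non-enolizable β-keto ester from retro-Claisen cleavage. The closest known reaction type is the Michael–Claisen synthesis of cyclohexane-1,3-diones from enones and malonic esters (dimedone type), here run with an α-substituted malonate. The two new stereocentres (quaternary C3, tertiary C4) arise without control and need none, because both are erased when ring A is aromatized. The step needs 1,4- over 1,2-addition, secured by the soft doubly stabilized nucleophile and the reversibility of carbonyl addition, and closure through the methyl rather than the methylene enolate, secured because only the former leads to a six-membered ring.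

**Step 3**
Reactants: 6 methyl 1-methoxy-2,4-dioxo-6-(2-phenylethyl)cyclohexane-1-carboxylate
Product: 8 4-methoxy-5-(2-phenylethyl)cyclohexane-1,3-dione, via keto acid 7 (not isolated)
Conditions: 2 M aq. NaOH (3 equiv), 80 °C; then conc. HCl to pH 1, 80 °C
Reagents that add atoms: sodium hydroxide, [Na+].[OH-] (its oxygen enters acid 7 and leaves again as CO2; no heavy atom of it remains in 8)
Why: Ester saponification takes place while the dione is protected as its enolate, and acidification then lets the β-keto acid decarboxylate through the usual cyclic transition state, as in the dimedone preparation, leaving C3 as a methoxy-bearing CH.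

**Step 4**
Reactants: 8 4-methoxy-5-(2-phenylethyl)cyclohexane-1,3-dione; 9 prenyl bromide (1-bromo-3-methylbut-2-ene)
Product: 10 4-methoxy-2-(3-methylbut-2-en-1-yl)-5-(2-phenylethyl)cyclohexane-1,3-dione
Conditions: KOH (1.0 equiv), H2O, prenyl bromide (1.5 equiv), 0 °C to rt; then aq. HCl
Reagents that add atoms: none
Why: Stetter-type alkylation of a cyclohexane-1,3-dione enolate in water, where hydrogen bonding to the enolate oxygens directs the soft allylic bromide to carbon, and C1 is the only doubly activated carbon of the ring.

**Step 5**
Reactants: 10 4-methoxy-2-(3-methylbut-2-en-1-yl)-5-(2-phenylethyl)cyclohexane-1,3-dione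
Product: 11 1,3-bis[(tert-butyldimethylsilyl)oxy]-6-methoxy-2-(3-methylbut-2-en-1-yl)-5-(2-phenylethyl)cyclohexa-1,3-diene
Conditions: TBSOTf (2.5 equiv), Et3N (4 equiv), CH2Cl2, 0 °C to rt; cold aq. NaHCO3 wash, crude used directly
Reagents that add atoms: tert-butyldimethylsilyl trifluoromethanesulfonate, CC(C)(C)[Si](C)(C)OS(=O)(=O)C(F)(F)F
Why: Soft enolization of a 1,3-diketone with silyl triflate and amine first silylates the enol oxygen and then, through the silyl-activated enone, removes a proton from the less hindered α' carbon C5 to give the 1,3-bis(silyloxy)-1,3-diene; a minor isomer enolized toward C3 would lead to the same arene in step 6.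

**Step 6**
Reactants: 11 1,3-bis[(tert-butyldimethylsilyl)oxy]-6-methoxy-2-(3-methylbut-2-en-1-yl)-5-(2-phenylethyl)cyclohexa-1,3-diene
Product: 12 1,3-bis[(tert-butyldimethylsilyl)oxy]-4-methoxy-2-(3-methylbut-2-en-1-yl)-5-(2-phenylethyl)benzene
Conditions: DDQ (1.05 equiv), PhMe, 0 °C
Reagents that add atoms: none
Why: Quinone dehydrogenation of a cyclohexa-1,3-diene: hydride abstraction from ring C4 gives a cation stabilized by both silyloxy groups, which loses the C3 proton to aromatize, and the silyl ethers keep the ortho-prenyl phenols masked so that oxidative chromene formation should not occur.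

**Step 7**
Reactants: 12 1,3-bis[(tert-butyldimethylsilyl)oxy]-4-methoxy-2-(3-methylbut-2-en-1-yl)-5-(2-phenylethyl)benzene
Product: 14 1,3,4-trimethoxy-2-(3-methylbut-2-en-1-yl)-5-(2-phenylethyl)benzene, via resorcinol 13 (not isolated)
Conditions: CsF (4 equiv), MeI (6 equiv), DMF, rt
Reagents that add atoms: iodomethane, CI
Why: Fluoride cleaves both aryl silyl ethers and the caesium phenoxides are O-methylated in the same flask (desilylation followed by Williamson ether synthesis), so the acid-sensitive ortho-prenyl resorcinol is never isolated.

**Step 8**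
Reactants: 14 1,3,4-trimethoxy-2-(3-methylbut-2-en-1-yl)-5-(2-phenylethyl)benzene
Product: 15 4-[2,3,6-trimethoxy-4-(2-phenylethyl)phenyl]-2-methylbutan-2-ol (target)
Conditions: Co(acac)2 (20 mol %), PhSiH3 (2 equiv), O2 (1 atm), THF/i-PrOH, rt
Reagents that add atoms: dioxygen, O=O
Why: Mukaiyama hydration: hydrogen-atom transfer from a cobalt hydride to the trisubstituted olefin gives the tertiary radical, which is trapped by O2 and reduced by the silane to the Markovnikov tertiary alcohol, while the arene and the ethers are inert.

**Compound list**
1 | 3-phenylpropanal | O=CCCc1ccccc1 | starting material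
2 | 1-(triphenylphosphoranylidene)propan-2-one | CC(=O)C=P(c1ccccc1)(c1ccccc1)c1ccccc1 | starting material
3 | (E)-6-phenylhex-3-en-2-one | CC(=O)/C=C/CCc1ccccc1 | intermediate
4 | dimethyl 2-methoxymalonate | COC(C(=O)OC)C(=O)OC | starting material
5 | dimethyl 2-methoxy-2-(5-oxo-1-phenylhexan-3-yl)propanedioate (racemic) | COC(=O)C(OC)(C(=O)OC)C(CCc1ccccc1)CC(C)=O | intermediate (not isolated)
6 | methyl 1-methoxy-2,4-dioxo-6-(2-phenylethyl)cyclohexane-1-carboxylate (racemic diastereomer mixture) | COC(=O)C1(OC)C(CCc2ccccc2)CC(=O)CC1=O | intermediate
7 | 1-methoxy-2,4-dioxo-6-(2-phenylethyl)cyclohexane-1-carboxylic acid (racemic diastereomer mixture) | OC(=O)C1(OC)C(CCc2ccccc2)CC(=O)CC1=O | intermediate (not isolated)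
8 | 4-methoxy-5-(2-phenylethyl)cyclohexane-1,3-dione (racemic diastereomer mixture) | COC1C(CCc2ccccc2)CC(=O)CC1=O | intermediate
9 | prenyl bromide (1-bromo-3-methylbut-2-ene) | CC(C)=CCBr | starting material
10 | 4-methoxy-2-(3-methylbut-2-en-1-yl)-5-(2-phenylethyl)cyclohexane-1,3-dione (racemic diastereomer mixture) | COC1C(CCc2ccccc2)CC(=O)C(CC=C(C)C)C1=O | intermediate
11 | 1,3-bis[(tert-butyldimethylsilyl)oxy]-6-methoxy-2-(3-methylbut-2-en-1-yl)-5-(2-phenylethyl)cyclohexa-1,3-diene (racemic diastereomer mixture) | COC1C(CCc2ccccc2)C=C(O[Si](C)(C)C(C)(C)C)C(CC=C(C)C)=C1O[Si](C)(C)C(C)(C)C | intermediate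
12 | 1,3-bis[(tert-butyldimethylsilyl)oxy]-4-methoxy-2-(3-methylbut-2-en-1-yl)-5-(2-phenylethyl)benzene | COc1c(CCc2ccccc2)cc(O[Si](C)(C)C(C)(C)C)c(CC=C(C)C)c1O[Si](C)(C)C(C)(C)C | intermediate
13 | 4-methoxy-2-(3-methylbut-2-en-1-yl)-5-(2-phenylethyl)benzene-1,3-diol (present as its caesium phenoxide) | COc1c(CCc2ccccc2)cc(O)c(CC=C(C)C)c1O | intermediate (not isolated)
14 | 1,3,4-trimethoxy-2-(3-methylbut-2-en-1-yl)-5-(2-phenylethyl)benzene | COc1cc(CCc2ccccc2)c(OC)c(OC)c1CC=C(C)C | intermediate
15 | 4-[2,3,6-trimethoxy-4-(2-phenylethyl)phenyl]-2-methylbutan-2-ol | COc1cc(CCc2ccccc2)c(OC)c(OC)c1CCC(C)(C)O | target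

**Step count**
Total steps: 8. Longest linear sequence: 8 steps, from 3-phenylpropanal 1 to target 15.

**Steps most likely to fail**

Step 2. The conjugate addition of the hindered tertiary malonate anion may reverse faster than the ring closes, leaving the enone to base-mediated self-condensation. The fallback sets out from 3 and forms the same two bonds in separate operations with a less hindered donor. Methyl methoxyacetate is enolized with LDA and silylated with TMSCl (THF, −78 °C) to the ketene silyl acetal 1,2-dimethoxy-1-(trimethylsilyloxy)ethene F1. TiCl4-promoted Mukaiyama–Michael addition of F1 to 3 (CH2Cl2, −78 °C, aqueous work-up) should give methyl 2-methoxy-5-oxo-3-(2-phenylethyl)hexanoate F2. KOtBu in THF (0 °C to rt, then acid) should close F2 through the methyl enolate in a Claisen condensation, which returns to the route at dione 8 and makes step 3 unnecessary.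

Step 6. Hydride abstraction may occur at the allylic and benzylic methylene of the prenyl group instead of ring C4, or silyl groups may be lost and the freed phenol may cyclize oxidatively onto the prenyl olefin. The fallback sets out from 11 and replaces hydride abstraction by selenenylation and selenoxide elimination. PhSeCl (CH2Cl2, −78 °C) should attack the terminal dienol ether carbon C5 anti to the C4 substituent, with loss of one silyl group, to give 3-[(tert-butyldimethylsilyl)oxy]-4-methoxy-2-(3-methylbut-2-en-1-yl)-5-(2-phenylethyl)-6-(phenylselanyl)cyclohex-2-en-1-one F3. Oxidation with mCPBA (1 equiv, −78 °C) and warming with i-Pr2NH should trigger syn elimination across C4–C5, and the dienone should tautomerize to 3-[(tert-butyldimethylsilyl)oxy]-4-methoxy-2-(3-methylbut-2-en-1-yl)-5-(2-phenylethyl)phenol F4. F4 is taken through the conditions of step 7 and returns to the route at 14.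

Step 4. O-alkylation of the enolate and a second C-alkylation at C1 may compete with mono-C-prenylation. The fallback sets out from 8 and moves the C1 functionalization to the arene stage. Dehydrogenation of 8 (10% Pd/C, mesitylene, reflux, argon sweep) should give 4-methoxy-5-(2-phenylethyl)benzene-1,3-diol F5. Methylation (MeI, K2CO3, acetone, reflux) should give 1,2,5-trimethoxy-3-(2-phenylethyl)benzene F6. n-BuLi (THF, 0 °C) should lithiate F6 at C1, the position between the C2 and C6 methoxy groups, and alkylation with prenyl bromide 9 (−78 °C to rt) returns to the route at 14, so that steps 5 to 7 are not needed.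

**Further compounds**
F1 | step 2 | 1,2-dimethoxy-1-(trimethylsilyloxy)ethene (E/Z mixture) | COC=C(OC)O[Si](C)(C)C
F2 | step 2 | methyl 2-methoxy-5-oxo-3-(2-phenylethyl)hexanoate (racemic diastereomer mixture) | COC(=O)C(OC)C(CCc1ccccc1)CC(C)=O
F3 | step 6 | 3-[(tert-butyldimethylsilyl)oxy]-4-methoxy-2-(3-methylbut-2-en-1-yl)-5-(2-phenylethyl)-6-(phenylselanyl)cyclohex-2-en-1-one (racemic diastereomer mixture) | COC1C(CCc2ccccc2)C([Se]c2ccccc2)C(=O)C(CC=C(C)C)=C1O[Si](C)(C)C(C)(C)C
F4 | step 6 | 3-[(tert-butyldimethylsilyl)oxy]-4-methoxy-2-(3-methylbut-2-en-1-yl)-5-(2-phenylethyl)phenol | COc1c(CCc2ccccc2)cc(O)c(CC=C(C)C)c1O[Si](C)(C)C(C)(C)C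
F5 | step 4 | 4-methoxy-5-(2-phenylethyl)benzene-1,3-diol | COc1c(O)cc(O)cc1CCc1ccccc1
F6 | step 4 | 1,2,5-trimethoxy-3-(2-phenylethyl)benzene | COc1cc(CCc2ccccc2)c(OC)c(OC)c1
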